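## Analysis of the target

The target 12 is the flavanone (2S)-7-hydroxy-2-(4-hydroxyphenyl)-6,8-bis(3-methylbut-2-enyl)chroman-4-one, in which benzo ring A is fused to the dihydropyranone ring C and the 4-hydroxyphenyl ring B sits on C2. C2 is the only stereocentre and is (S), so one absolute configuration has to be kept and no relative stereochemistry has to be controlled. That centre is fragile, because it is benzylic, carries the ring oxygen O1 and lies beta to the C4 ketone, so that enolisation towards C3 permits retro-oxa-Michael opening of ring C and reclosure with loss of configuration. Base, long heating and a free 4'-phenol (through a quinone methide) all favour this pathway. The prenyl groups are sensitive to acid, since each is ortho to the C7 hydroxyl and a protonated trisubstituted alkene is captured by that oxygen as a 2,2-dimethylchroman. The difficulty lies in ring A, where the C7 oxygen must be flanked by C-prenyl groups on both C6 and C8, while direct prenylation of such phenols gives O-alkylation and mixtures of positions and degrees of substitution. The plan rests on two facts: each prenyl chain is an allyl group whose terminal CH2 is replaced by C(CH3)2, and C6 and C8 are exactly the two ortho positions of O7, to which an O7-allyl group is delivered by a [3,3]-sigmatropic shift. Rings A, B and C, both phenols, the ketone and the (S) centre are already present in (S)-liquiritigenin 1.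

## Retrosynthetic reasoning

12 ⇒ 11. Only the O–Si bond at the 4'-oxygen is cut. The silyl group is kept to the end because a free 4'-phenol would compete in the second etherification and would ease racemisation in the heated steps. The forward desilylation must avoid both free phenoxide and strong acid.

11 ⇒ 7 + 8. Both trisubstituted side-chain C=C bonds are cut, giving the diallyl flavanone 7 and two molecules of 2-methylbut-2-ene 8. Cutting here, and not at the aryl–CH2 bonds, leaves the carbons on C6 and C8 in place, so the regiochemical problem of ring A is handed to a step that cannot misplace them. The two alkenes are of the same kind, so one operation serves both. The forward reaction must exchange =CH2 for =C(CH3)2 twice, under neutral conditions, without moving a double bond into conjugation with ring A.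

7 ⇒ 6. The aryl–CH2 bond at C6 is cut and the allyl group is returned to O7, giving the allyl ether 6. A [3,3] shift can only deliver the allyl carbon to an ortho position of O7, and in 6 only C6 is left, so the forward shift has a single productive outcome.

6 ⇒ 5 + 2. The O7–CH2 bond is cut, giving the ortho-allylphenol 5 and allyl alcohol 2. The forward etherification is a redox condensation under neutral conditions, which spares C2.

5 ⇒ 4. The aryl–CH2 bond at C8 is cut and the allyl group is again returned to O7, giving the allyl ether 4. In the forward shift both ortho positions are open. C8, which lies between the two oxygen-bearing carbons C7 and C8a, is the expected terminus, and 5 is isolated. A share of the shift going to C6 would not be a wrong product in the end, because the same two operations would fill C8 afterwards.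

4 ⇒ 3 ⇒ 1 + 2. The O4'–Si bond and then the O7–CH2 bond are cut, arriving at 1 and 2. Compound 1 already holds rings A, B and C and the (S) centre, so no stereocentre has to be made. The forward allylation must distinguish the two phenols, and their acidity difference (O7–H is para to the C4 carbonyl) is the handle.

## Alternatives that were turned down

Alternative 1: Ring A is built, not bought. The benzene ring is cut into the prenylated siloxyalkyne A2 and the prenylated unsaturated diazoketone A3.
- Forward key step: irradiation of A3 in the presence of A2 starts a cascade of Wolff rearrangement to a vinylketene, ketene–alkyne [2+2] cycloaddition, four-electron opening of the cyclobutenone and six-electron closure (a Danheiser-type benzannulation). It should give the resorcinol monosilyl ether A1, with the future C7 hydroxyl between both prenyl groups and the future O1 silylated.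
- For: every substituent position on ring A follows from the connectivity of the two partners, so no C6/C8 or O/C question arises. The only activated free position of A1 is the future C4a, so a later acylation should also be regioselective. On regiocontrol it is stronger than the chosen route, and it never heats a stereocentre.
- Against: A1 has neither ring C, ring B nor the stereocentre. Desilylation, acylation at C4a, attachment of the ring B unit and an enantioselective oxa-Michael closure would follow, and that closure is an unreliable way to set C2 in a flavanone with no extra activating group. A3 has a doubly allylic CH2 next to the enone and is prone to conjugation. A2 is a sensitive ynol ether. Each needs several steps.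
- Comparison: roughly twice the step count. The chosen route offers a purchased enantiopure ring system and removes the regiochemical question by filling both ortho positions of O7.

Alternative 2: Ring C is cut at O1–C8a, leading back to the anti-1,3-diol aryl bromide A5.
- Forward key step: an Ullmann-type intramolecular O-arylation under CuI catalysis with a phenanthroline ligand and a carbonate base, hot, joins the C2 hydroxyl to C8a and should give the cis-flavan-4-ol A4. Oxidation at C4 and removal of two methoxymethyl ethers would follow.
- For: C2 is set in the open chain by reagent-controlled carbonyl chemistry and is untouched in the ring closure. A flavan-4-ol cannot open by a retro-oxa-Michael reaction, so the hot basic coupling does not endanger C2. On configurational safety it is stronger than the chosen route, which carries the ketone through two thermal steps.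
- Against: A5 is a pentasubstituted bromoarene that already carries both prenyl groups, so the prenylation problem is moved, not solved. Two stereocentres are made and one is then oxidised away. The bromide is flanked on both sides, which slows the coupling. The final acetal cleavage needs acid next to an ortho-prenylphenol, which invites chroman formation.
- Comparison: well over ten steps. The chosen route offers brevity, a bought stereocentre and an acid-free end game.

Alternative 3: Ring A is cut into the symmetrical ketone A7 and the malonate A8.
- Forward key step: the enolate of A7 displaces ethoxide from A8, the second alpha carbon then attacks an ester carbonyl under alkoxide base, and tautomerisation should give the resorcylate A6.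
- For: the hidden symmetry is real, since the C7 carbon with its two prenylated neighbours is the ketone carbon of A7. The materials are cheap, no transition metal is needed and both prenyl groups are placed regiospecifically. On cost and regiocontrol it equals or beats the chosen route.
- Against: after the first C–C bond, O-cyclisation of the enolate oxygen onto the ester may compete with the C-cyclisation that closes the carbocycle. A6 carries only an ester where the C4 chain must grow, so ester-to-ketone conversion, condensation with the ring B unit and an asymmetric oxa-Michael closure remain. C2 would again depend on that weak asymmetric step.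
- Comparison: about ten or more steps, with the stereocentre set late and uncertainly. The chosen route offers a stereocentre of known configuration from the start.

Key step: step 6

Assumption: commercial natural liquiritigenin is taken to be the (2S) enantiomer in high optical purity, to be checked by chiral HPLC before use. The first Claisen shift is taken to go mainly to C8, as is usual for 7-allyloxy benzopyranones, so the route is written through the 8-allyl compound 5.

## Route

Step 1
Reactants: 1 (S)-liquiritigenin, (2S)-7-hydroxy-2-(4-hydroxyphenyl)chroman-4-one; 2 allyl alcohol
Product: 3 (2S)-7-(allyloxy)-2-(4-hydroxyphenyl)chroman-4-one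
Conditions: allyl alcohol (1.05 equiv), PPh3, DIAD (1.05 equiv each, slow addition), THF, 0 °C to rt
Reagents that add atoms: none
Why: Mitsunobu etherification: the PPh3/DIAD betaine is protonated by the more acidic phenol, the 7-OH para to the C4 carbonyl (a vinylogous acid, roughly two pKa units stronger than the 4'-OH), and the 7-phenoxide displaces the allyloxyphosphonium ion, so one equivalent of reagents should give mainly O7 mono-allylation. The medium stays essentially neutral, so ring C does not open and C2 keeps its (S) configuration.

Step 2
Reactants: 3 (2S)-7-(allyloxy)-2-(4-hydroxyphenyl)chroman-4-one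
Product: 4 (2S)-7-(allyloxy)-2-[4-(tert-butyldimethylsilyloxy)phenyl]chroman-4-one
Conditions: TBSCl, imidazole, DMF, 0 °C to rt
Reagents that add atoms: tert-butyldimethylsilyl chloride (TBSCl), CC(C)(C)[Si](C)(C)Cl
Why: Imidazole-assisted silylation of the one remaining phenol. The silyl ether removes the free 4'-OH that would compete in step 4 and would ease racemisation in the hot steps.

Step 3
Reactants: 4 (2S)-7-(allyloxy)-2-[4-(tert-butyldimethylsilyloxy)phenyl]chroman-4-one
Product: 5 (2S)-8-allyl-7-hydroxy-2-[4-(tert-butyldimethylsilyloxy)phenyl]chroman-4-one
Conditions: 1,2-dichlorobenzene (degassed), 200–210 °C, sealed vessel (microwave), Ar; chromatography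
Reagents that add atoms: none
Why: Aromatic Claisen rearrangement: a suprafacial [3,3]-sigmatropic shift moves the O7-allyl group to an ortho carbon and tautomerisation restores the arene. C8 is the expected terminus because the C7–C8 bond, between the two oxygen-bearing carbons, has the higher double-bond character, and any share of the shift that goes to C6 is removed by chromatography. No acid or base is added, and the aryl silyl ether and the ketone are thermally inert.

Step 4
Reactants: 5 (2S)-8-allyl-7-hydroxy-2-[4-(tert-butyldimethylsilyloxy)phenyl]chroman-4-one; 2 allyl alcohol
Product: 6 (2S)-8-allyl-7-(allyloxy)-2-[4-(tert-butyldimethylsilyloxy)phenyl]chroman-4-one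
Conditions: allyl alcohol, PPh3, DIAD, THF, 0 °C to rt
Reagents that add atoms: none
Why: Second Mitsunobu etherification, with the 7-OH now the only free phenol. It is a para-acyl phenol and acidic enough to react despite one ortho substituent, and the neutral conditions again spare C2.

Step 5
Reactants: 6 (2S)-8-allyl-7-(allyloxy)-2-[4-(tert-butyldimethylsilyloxy)phenyl]chroman-4-one
Product: 7 (2S)-6,8-diallyl-7-hydroxy-2-[4-(tert-butyldimethylsilyloxy)phenyl]chroman-4-one
Conditions: 1,2-dichlorobenzene (degassed), 210 °C, sealed vessel (microwave), Ar
Reagents that add atoms: none
Why: Second aromatic Claisen rearrangement: C6 is the only free ortho position of O7 in 6, so the [3,3] shift and tautomerisation can give only 7. A shift to the occupied C8 is reversible and unproductive, because no hydrogen is there for rearomatisation and the para position C4a is a ring-fusion carbon.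

Step 6
Reactants: 7 (2S)-6,8-diallyl-7-hydroxy-2-[4-(tert-butyldimethylsilyloxy)phenyl]chroman-4-one; 8 2-methylbut-2-ene
Product: 11 (2S)-7-hydroxy-6,8-bis(3-methylbut-2-enyl)-2-[4-(tert-butyldimethylsilyloxy)phenyl]chroman-4-one, via the 6-allyl-8-prenyl flavanone 9 (not isolated), via the 8-allyl-6-prenyl flavanone 10 (not isolated)
Conditions: second-generation Grubbs catalyst RuCl2(H2IMes)(PCy3)(=CHPh) (5–10 mol %), 1,4-benzoquinone (10 mol %), 2-methylbut-2-ene (large excess)/CH2Cl2, 40 °C, sealed tube, Ar
Reagents that add atoms: none
Why: Olefin cross-metathesis by the Chauvin mechanism: after loss of PCy3 the ruthenium alkylidene adds [2+2] to a terminal allyl alkene of 7, the ruthenacyclobutane cycloreverts, and exchange with 8 (which supplies the Ru=C(CH3)2 carrier) replaces each terminal CH2 by C(CH3)2, releasing propene and passing through 9 and 10. The closest known reaction type is the cross-metathesis of ortho-allylphenols and other allylarenes with 2-methylbut-2-ene to give prenylarenes. No ring is closed, because the two allyl groups are meta to each other across C7 and joining them would need an impossibly strained bridged ring; no stereocentre is formed, and C2 is untouched in a neutral medium at 40 °C. Cross- over self-metathesis is secured by the large excess of 8, and completion at both chains by the fact that the hindered trisubstituted prenyl alkenes do not re-enter the cycle and so act as a sink. If the catalyst transfers the ethylidene end of 8 instead, the resulting disubstituted alkene stays metathesis-active and is corrected by further exchange. Migration of an allyl double bond into conjugation with ring A is the main side reaction; it is caused by ruthenium hydrides and is held back by the benzoquinone additive and the low temperature. The free 7-OH, the ketone and the aryl silyl ether are tolerated by this catalyst.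

Step 7
Reactants: 11 (2S)-7-hydroxy-6,8-bis(3-methylbut-2-enyl)-2-[4-(tert-butyldimethylsilyloxy)phenyl]chroman-4-one
Product: 12 (2S)-7-hydroxy-2-(4-hydroxyphenyl)-6,8-bis(3-methylbut-2-enyl)chroman-4-one (target)
Conditions: TBAF, AcOH (1:1), THF, 0 °C
Reagents that add atoms: none
Why: Fluoride-induced cleavage of the aryl silyl ether, driven by Si–F bond formation and fast at 0 °C for a phenolic silyl group. Acetic acid protonates the liberated phenoxide at once, so neither base-induced opening of ring C nor acid-induced cyclisation of a prenyl group onto O7 should occur.

## Compound list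

1 | (S)-liquiritigenin, (2S)-7-hydroxy-2-(4-hydroxyphenyl)chroman-4-one | Oc1ccc2c(c1)O[C@H](c1ccc(O)cc1)CC2=O | starting material
2 | allyl alcohol (prop-2-en-1-ol) | C=CCO | starting material
3 | (2S)-7-(allyloxy)-2-(4-hydroxyphenyl)chroman-4-one | C=CCOc1ccc2c(c1)O[C@H](c1ccc(O)cc1)CC2=O | intermediate
4 | (2S)-7-(allyloxy)-2-[4-(tert-butyldimethylsilyloxy)phenyl]chroman-4-one | C=CCOc1ccc2c(c1)O[C@H](c1ccc(O[Si](C)(C)C(C)(C)C)cc1)CC2=O | intermediate
5 | (2S)-8-allyl-7-hydroxy-2-[4-(tert-butyldimethylsilyloxy)phenyl]chroman-4-one | Oc1ccc2c(c1CC=C)O[C@H](c1ccc(O[Si](C)(C)C(C)(C)C)cc1)CC2=O | intermediate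
6 | (2S)-8-allyl-7-(allyloxy)-2-[4-(tert-butyldimethylsilyloxy)phenyl]chroman-4-one | C=CCOc1ccc2c(c1CC=C)O[C@H](c1ccc(O[Si](C)(C)C(C)(C)C)cc1)CC2=O | intermediate
7 | (2S)-6,8-diallyl-7-hydroxy-2-[4-(tert-butyldimethylsilyloxy)phenyl]chroman-4-one | C=CCc1cc2c(c(CC=C)c1O)O[C@H](c1ccc(O[Si](C)(C)C(C)(C)C)cc1)CC2=O | intermediate
8 | 2-methylbut-2-ene | CC=C(C)C | starting material
9 | (2S)-6-allyl-7-hydroxy-8-(3-methylbut-2-enyl)-2-[4-(tert-butyldimethylsilyloxy)phenyl]chroman-4-one | C=CCc1cc2c(c(CC=C(C)C)c1O)O[C@H](c1ccc(O[Si](C)(C)C(C)(C)C)cc1)CC2=O | intermediate
10 | (2S)-8-allyl-7-hydroxy-6-(3-methylbut-2-enyl)-2-[4-(tert-butyldimethylsilyloxy)phenyl]chroman-4-one | CC(C)=CCc1cc2c(c(CC=C)c1O)O[C@H](c1ccc(O[Si](C)(C)C(C)(C)C)cc1)CC2=O | intermediate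
11 | (2S)-7-hydroxy-6,8-bis(3-methylbut-2-enyl)-2-[4-(tert-butyldimethylsilyloxy)phenyl]chroman-4-one | CC(C)=CCc1cc2c(c(CC=C(C)C)c1O)O[C@H](c1ccc(O[Si](C)(C)C(C)(C)C)cc1)CC2=O | intermediate
12 | (2S)-7-hydroxy-2-(4-hydroxyphenyl)-6,8-bis(3-methylbut-2-enyl)chroman-4-one | CC(C)=CCc1cc2c(c(CC=C(C)C)c1O)O[C@H](c1ccc(O)cc1)CC2=O | target

## Step count and least certain steps

Total: 7 steps. Longest linear sequence: 7 steps, from 1 to 12.

Step 6 (key step). The most likely failure is incomplete exchange at one chain together with migration of an allyl double bond into conjugation with ring A. Ruthenium hydrides from catalyst decay cause the migration, and the free, acidic 7-OH lying between both alkenes may favour their formation. The result would be mixed or chain-shortened material that is hard to separate. The fallback masks that phenol. It sets out from 7, which is silylated on O7 (TBSCl, imidazole, DMF, 40 °C) to (2S)-6,8-diallyl-7-(tert-butyldimethylsilyloxy)-2-[4-(tert-butyldimethylsilyloxy)phenyl]chroman-4-one F1. Cross-metathesis of F1 with 8 under the same ruthenium catalyst should give (2S)-7-(tert-butyldimethylsilyloxy)-6,8-bis(3-methylbut-2-enyl)-2-[4-(tert-butyldimethylsilyloxy)phenyl]chroman-4-one F2. Removal of both silyl groups with TBAF/AcOH returns to the route at 12.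

Step 1. Discrimination between the two phenols may be imperfect, leading to some 4'-O-allylation and bis-allylation, because the 4'-OH is still acidic enough for the Mitsunobu reaction. The fallback differentiates the oxygens by leaving-group ability instead. It sets out from 1, which is silylated on both phenols (TBSCl, imidazole, DMF) to (2S)-7-(tert-butyldimethylsilyloxy)-2-[4-(tert-butyldimethylsilyloxy)phenyl]chroman-4-one F3. One equivalent of TBAF buffered with AcOH (THF, −20 °C) should preferentially cleave the silyl group on O7, whose para-acyl phenoxide is the better leaving group, giving (2S)-7-hydroxy-2-[4-(tert-butyldimethylsilyloxy)phenyl]chroman-4-one F4. Mitsunobu allylation of F4 with 2 gives 4, where the route is rejoined.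

Step 3. The shift may divide between C8 and C6 more evenly than expected, so that isolating 5 alone costs material. The fallback gives up the separation and relies on convergence. It sets out from 4, whose rearrangement mixture is carried on unseparated; the part that has gone to C6 is (2S)-6-allyl-7-hydroxy-2-[4-(tert-butyldimethylsilyloxy)phenyl]chroman-4-one F5. Mitsunobu etherification of F5 with 2, beside 5, should give (2S)-6-allyl-7-(allyloxy)-2-[4-(tert-butyldimethylsilyloxy)phenyl]chroman-4-one F6. Its only free ortho position is C8, so its Claisen shift under the conditions of step 5 arrives at 7, where the route is rejoined.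

Step 5. Partial loss of configuration at C2 may occur by reversible thermal opening and reclosure of ring C during prolonged heating, helped by the acidic phenolic product. The same concern applies more mildly to step 3; step 5 needs the harder conditions because C6 is the less favoured terminus. The fallback restores the configuration instead of preserving it. It sets out from 7 of lowered optical purity, which contains the enantiomer (2R)-6,8-diallyl-7-hydroxy-2-[4-(tert-butyldimethylsilyloxy)phenyl]chroman-4-one F7. Kinetic resolution by Noyori-type asymmetric transfer hydrogenation (RuCl(p-cymene)[(R,R)-TsDPEN], HCO2H/Et3N 5:2, EtOAc, rt) is applied; the phenol stays un-ionised in this acidic medium. The catalyst that delivers the (4R)-carbinol should consume F7 in the matched sense, as the cis-alcohol (2R,4R)-6,8-diallyl-2-[4-(tert-butyldimethylsilyloxy)phenyl]chromane-4,7-diol F8. The unreduced (2S)-ketone is separated by chromatography and re-enters the route as 7.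

Step 7. If buffering is insufficient, the phenoxides formed on desilylation may open ring C and erode C2. If the medium is made more acidic to prevent that, a prenyl chain may cyclise onto O7. The fallback reverses the order of the last two operations. It sets out from 7, whose silyl ether is removed before the metathesis (HF·pyridine, THF/pyridine, 0 °C). Acid is harmless at that stage because monosubstituted allyl alkenes are not protonated to stabilised cations. This should give (2S)-6,8-diallyl-7-hydroxy-2-(4-hydroxyphenyl)chroman-4-one F9. Cross-metathesis of F9 with 8 under the conditions of step 6 then arrives directly at 12.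

## Further compounds

F1 | step 6 | (2S)-6,8-diallyl-7-(tert-butyldimethylsilyloxy)-2-[4-(tert-butyldimethylsilyloxy)phenyl]chroman-4-one | C=CCc1cc2c(c(CC=C)c1O[Si](C)(C)C(C)(C)C)O[C@H](c1ccc(O[Si](C)(C)C(C)(C)C)cc1)CC2=O
F2 | step 6 | (2S)-7-(tert-butyldimethylsilyloxy)-6,8-bis(3-methylbut-2-enyl)-2-[4-(tert-butyldimethylsilyloxy)phenyl]chroman-4-one | CC(C)=CCc1cc2c(c(CC=C(C)C)c1O[Si](C)(C)C(C)(C)C)O[C@H](c1ccc(O[Si](C)(C)C(C)(C)C)cc1)CC2=O
F3 | step 1 | (2S)-7-(tert-butyldimethylsilyloxy)-2-[4-(tert-butyldimethylsilyloxy)phenyl]chroman-4-one | CC(C)(C)[Si](C)(C)Oc1ccc2c(c1)O[C@H](c1ccc(O[Si](C)(C)C(C)(C)C)cc1)CC2=O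
F4 | step 1 | (2S)-7-hydroxy-2-[4-(tert-butyldimethylsilyloxy)phenyl]chroman-4-one | Oc1ccc2c(c1)O[C@H](c1ccc(O[Si](C)(C)C(C)(C)C)cc1)CC2=O
F5 | step 3 | (2S)-6-allyl-7-hydroxy-2-[4-(tert-butyldimethylsilyloxy)phenyl]chroman-4-one | C=CCc1cc2c(cc1O)O[C@H](c1ccc(O[Si](C)(C)C(C)(C)C)cc1)CC2=O
F6 | step 3 | (2S)-6-allyl-7-(allyloxy)-2-[4-(tert-butyldimethylsilyloxy)phenyl]chroman-4-one | C=CCc1cc2c(cc1OCC=C)O[C@H](c1ccc(O[Si](C)(C)C(C)(C)C)cc1)CC2=O
F7 | step 5 | (2R)-6,8-diallyl-7-hydroxy-2-[4-(tert-butyldimethylsilyloxy)phenyl]chroman-4-one | C=CCc1cc2c(c(CC=C)c1O)O[C@@H](c1ccc(O[Si](C)(C)C(C)(C)C)cc1)CC2=O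
F8 | step 5 | (2R,4R)-6,8-diallyl-2-[4-(tert-butyldimethylsilyloxy)phenyl]chromane-4,7-diol | C=CCc1cc2c(c(CC=C)c1O)O[C@@H](c1ccc(O[Si](C)(C)C(C)(C)C)cc1)C[C@H]2O
F9 | step 7 | (2S)-6,8-diallyl-7-hydroxy-2-(4-hydroxyphenyl)chroman-4-one | C=CCc1cc2c(c(CC=C)c1O)O[C@H](c1ccc(O)cc1)CC2=O
A1 | alternative 1 | 2,6-bis(3-methylbut-2-enyl)-3-(triisopropylsilyloxy)phenol | CC(C)=CCc1ccc(O[Si](C(C)C)(C(C)C)C(C)C)c(CC=C(C)C)c1O
A2 | alternative 1 | triisopropyl[(5-methylhex-4-en-1-yn-1-yl)oxy]silane | CC(C)=CCC#CO[Si](C(C)C)(C(C)C)C(C)C
A3 | alternative 1 | (3E)-1-diazo-7-methylocta-3,6-dien-2-one | CC(C)=CC/C=C/C(=O)C=[N+]=[N-]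
A4 | alternative 2 | (2S,4S)-7-(methoxymethoxy)-2-[4-(methoxymethoxy)phenyl]-6,8-bis(3-methylbut-2-enyl)chroman-4-ol | CC(C)=CCc1cc2c(c(CC=C(C)C)c1OCOC)O[C@H](c1ccc(OCOC)cc1)C[C@@H]2O
A5 | alternative 2 | (1S,3S)-1-[2-bromo-4-(methoxymethoxy)-3,5-bis(3-methylbut-2-enyl)phenyl]-3-[4-(methoxymethoxy)phenyl]propane-1,3-diol | CC(C)=CCc1cc([C@@H](O)C[C@H](O)c2ccc(OCOC)cc2)c(Br)c(CC=C(C)C)c1OCOC
A6 | alternative 3 | ethyl 2,4-dihydroxy-3,5-bis(3-methylbut-2-enyl)benzoate | CCOC(=O)c1cc(CC=C(C)C)c(O)c(CC=C(C)C)c1O
A7 | alternative 3 | 2,10-dimethylundeca-2,9-dien-6-one | CC(C)=CCCC(=O)CCC=C(C)C
A8 | alternative 3 | diethyl (ethoxymethylene)malonate | CCOC=C(C(=O)OCC)C(=O)OCC
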